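The numbers in the tables stem from a simulated flask with made-up constants.

In a one-step world, starting material (S) and partner (B) react with rate kSB, and that rate integrates in closed form. Let G be ln(B/S) minus its value at the charge, and let Δ = B − S, which stays constant as the flask runs. Then G = kΔt, a straight line through zero. Starting material is the limiting reagent in the maple run. Δ is 1.20 M in the maple and oak runs, and 1.20 M in the ash run.

| flask | starting material | partner | free catalyst | time |
|---|---|---|---|---|
| maple | 0.800 M | 2.00 M | 0.00800 M |  |
| ash | 0.480 M | 1.68 M | 0.00800 M |  |
| oak | 0.800 M | 2.00 M | 0.0160 M |  |
| alder | 0.800 M | 2.00 M | 0.0370 M | 150 min |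

- maple run (time / min: [product] / M): 6.0: 0.207; 9.5: 0.277; 15: 0.333; 24: 0.418; 38: 0.505; 60: 0.598; 95: 0.689; 150: 0.749
- ash run (time / min: [product] / M): 6.0: 0.099; 9.5: 0.143; 15: 0.187; 24: 0.232; 38: 0.279; 60: 0.344; 95: 0.400; 150: 0.460
- oak run (time / min: [product] / M): 6.0: 0.295; 9.5: 0.354; 15: 0.431; 24: 0.497; 38: 0.555; 60: 0.636; 95: 0.699; 150: 0.768

(scatter of a reading: 0.006 M)

- order of the initial rate in [free catalyst], near the charge of the maple run, the rate being that where two percent of its starting material are product
- the ash run starts with 0.320 M less of starting material and of partner than the maple run, and with no product. Compared where both hold the same amount of starting material, once fifteen percent of what the ash run was charged with has turned into product, is the ash run faster, slower or alike (within a tenth)?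
- product in the alder run at 150 min, as a share of the starting material charged

Here is my reckoning. In the maple run, G is 1.02 at 60 min and 2.28 at 150 min. So the late slope is m = 0.0140 /min.

That late line misses zero. At 60 min the maple run stands 0.179 above it. The ash run, with the same catalyst charge, stands 0.190 above it. The oak run stands 0.360 above it, twice the maple gain on twice the catalyst. So I carry b = 22.5 /M, the burst gain in G per unit of free catalyst charged.

At 6.0 min the maple run has earned 0.106 of its gain. If the burst fades exponentially, its life is 6.72 min and its starting slope is 0.0267 /min. The catalysed term scales with catalyst, so the order equals its share of the rate, 0.656.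

For the comparison, S and B coincide at the shared point, so the rates stand as the slopes of G. The ash run has turned 20.6 % of its charge by 6.0 min, past the mark. The maple run at 15 min holds what the ash run holds at 2.71 % turned, short of the mark. Even these bounds give a ratio of 1.48, so the ash run is faster.

For the alder run, G at 150 min is 2.94, which gives 96.7 %.

The weak link is the life, read from one point. The 9.5 min reading gives 5.99 min, and with it an order of 0.681.

The forecast, made from the same runs, says 0.66, faster and 96.6 %. Its ground: “The burst therefore scales with catalyst and looks like first-order catalyst death”.

The flask gives 0.64, faster (ratio 2.0) and 96.8 %.

    free catalyst + starting material ⇌ catalyst-substrate complex (23.34 /M/min, 42.36 /min)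
    catalyst-substrate complex + partner → product + free catalyst (8.700 /M/min)
    free catalyst → spent catalyst (0.2064 /min)
    starting material + partner → product (0.01206 /M/min)

In the ash run, my estimated gain of 0.180 leaves an estimated 25.6 min to half conversion, and that run gives 25.8 min. In the alder run, catalyst-substrate complex carried starting material to product in the early minutes, while free catalyst went over to spent catalyst with constant 0.206 /min, a life of 4.85 min for the free form. The uncatalysed step, 0.0121 /M/min, ran beside it and on after it, and at 150 min the alder run held 0.0260 M of starting material.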